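The route rests on disconnecting the O1–C2 bond of the dihydrobenzofuran (benzo ring A, 2-aryl ring C). C2 is benzylic and para to the ring C oxygen, so its hydroxyl ionises readily, and O1 sits ortho to C3a, poised for five-membered closure. In one acid-mediated operation a MOM-protected acyclic 1,3-diol, whose C3 comes from an Evans syn aldol, loses its acetal, ionises at C2 and cyclises to the 2,3-trans ring. The derived benzylic bromide alkylates an (R)-β-benzylbutyrolactone; the erythro glycerol ether is then built on the second lactone aryl ring (ring B) by Evans aldol, Mitsunobu inversion and reduction, before hydrogenolysis.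

Key step: step 8

Remark: the target is read as the (3R,4R)-trans lactone carrying a (2S,3R)-trans dihydrobenzofuran and a (1R,2S)-erythro (anti) arylglycerol ether; ring D is the aryl ring of the glycerol unit; compounds 1, 7, 10, 18 and 27 are taken as commercial.

Step 1
Reactants: 1 methyl vanillate
Product: 2 methyl 4-(allyloxy)-3-methoxybenzoate
Conditions: allyl bromide, K2CO3, acetone, reflux
Reagents that add atoms: allyl bromide C=CCBr
Why: Williamson ether synthesis in which the phenoxide of 1 displaces bromide from allyl bromide at oxygen.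

Step 2
Reactants: 2 methyl 4-(allyloxy)-3-methoxybenzoate
Product: 3 methyl 3-allyl-4-hydroxy-5-methoxybenzoate
Conditions: N,N-diethylaniline, 200 °C
Reagents that add atoms: none
Why: Aromatic Claisen rearrangement, the [3,3] shift delivering the allyl group to the only free ortho carbon before the dienone tautomerises to the phenol.

Step 3
Reactants: 3 methyl 3-allyl-4-hydroxy-5-methoxybenzoate
Product: 4 methyl 3-allyl-5-methoxy-4-(methoxymethoxy)benzoate
Conditions: MOMCl, iPr2NEt, CH2Cl2, 0 °C to rt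
Reagents that add atoms: chloromethyl methyl ether COCCl
Why: O-alkylation of the phenol gives a MOM acetal that should survive ozone, chlorite, boron enolate chemistry and borohydride and is cleaved by the acid of step 8.

Step 4
Reactants: 4 methyl 3-allyl-5-methoxy-4-(methoxymethoxy)benzoate
Product: 6 2-[3-methoxy-5-(methoxycarbonyl)-2-(methoxymethoxy)phenyl]acetic acid, via arylacetaldehyde 5 (not isolated)
Conditions: O3, CH2Cl2, −78 °C, then Me2S; then NaClO2, NaH2PO4, 2-methylbut-2-ene, t-BuOH/H2O, 0 °C to rt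
Reagents that add atoms: ozone [O-][O+]=O; sodium chlorite [Na+].[O-]Cl=O
Why: Ozonolysis of the terminal alkene (far faster than attack on the ester-deactivated arene) with reductive work-up, followed by Pinnick oxidation of the sensitive arylacetaldehyde, should give the arylacetic acid.

Step 5
Reactants: 6 2-[3-methoxy-5-(methoxycarbonyl)-2-(methoxymethoxy)phenyl]acetic acid; 7 (S)-4-benzyloxazolidin-2-one
Product: 9 N-(arylacetyl) derivative of (S)-4-benzyloxazolidin-2-one, via mixed pivalic anhydride 8 (not isolated)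
Conditions: PivCl, Et3N, THF, −20 °C; then 7, LiCl, −20 °C to rt
Reagents that add atoms: none
Why: N-acylation of the lithium-coordinated oxazolidinone (LiCl/Et3N) by the mixed pivalic anhydride at its less hindered carbonyl.

Step 6
Reactants: 9 N-(arylacetyl)oxazolidinone; 10 4-(benzyloxy)-3-methoxybenzaldehyde
Product: 11 (2S,3S) syn aldol adduct
Conditions: Bu2BOTf, iPr2NEt, CH2Cl2, −78 to 0 °C; 10, −78 to 0 °C; then pH 7 buffer, MeOH, H2O2, 0 °C
Reagents that add atoms: none
Why: Evans syn aldol in which the Z dibutylboron enolate adds through a Zimmerman–Traxler chair on the face opposite the benzyl group of the (S)-auxiliary, setting the aryl-bearing carbon (future C3, the only centre that must persist) and the carbinol carbon as the (2S,3S) syn adduct.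

Step 7
Reactants: 11 (2S,3S) syn aldol adduct
Product: 12 methyl 3-[(1S,2R)-1-(4-benzyloxy-3-methoxyphenyl)-1,3-dihydroxypropan-2-yl]-5-methoxy-4-(methoxymethoxy)benzoate
Conditions: NaBH4, THF/H2O (4:1), 0 °C to rt
Reagents that add atoms: none
Why: Reductive removal of the auxiliary, NaBH4 in aqueous THF reducing the activated imide carbonyl (assisted by the β-hydroxyl) but not the aryl methyl ester, so the 1,3-diol forms with both stereocentres intact.

Step 8
Reactants: 12 methyl 3-[(1S,2R)-1-(4-benzyloxy-3-methoxyphenyl)-1,3-dihydroxypropan-2-yl]-5-methoxy-4-(methoxymethoxy)benzoate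
Product: 14 methyl (2S,3R)-2-(4-benzyloxy-3-methoxyphenyl)-3-(hydroxymethyl)-7-methoxy-2,3-dihydrobenzofuran-5-carboxylate, via phenol triol 13 (not isolated)
Conditions: HCl (1.25 M in MeOH), 0 to 40 °C
Reagents that add atoms: none
Why: Acid-catalysed acetal methanolysis frees the ring A phenol (13); protonation of the benzylic C2 hydroxyl and loss of water, assisted by the para benzyloxy oxygen of ring C, gives a quinone-methide-like benzylic cation that the phenol oxygen O1 captures to form the O1–C2 bond. The closest known reaction type is the acid-catalysed dehydrative cycloetherification of 2-(2-hydroxyaryl)-1-arylpropane-1,3-diols, the laboratory counterpart of quinone methide trapping in phenylcoumaran biosynthesis. The five-membered ring closes in the 5-exo-trig mode (O1 adds to the trigonal cationic C2 while the delocalised π system stays outside the new ring). C2 is controlled by the C3 stereocentre set in step 6: closure with the aryl group and CH2OH on opposite faces is favoured kinetically and, because ionisation is reversible, thermodynamically, so the 2,3-trans (2S,3R) isomer should form whatever the configuration of the original carbinol. The step needs ionisation at C2 only, secured by the ester para to O1 that suppresses quinone methide formation from ring A, and it needs O1 to win over the primary hydroxyl and methanol, secured by ring size (five against four) and by the reversibility of methyl ether formation.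

Step 9
Reactants: 14 methyl (2S,3R)-2-(4-benzyloxy-3-methoxyphenyl)-3-(hydroxymethyl)-7-methoxy-2,3-dihydrobenzofuran-5-carboxylate
Product: 15 methyl (2S,3R)-3-(benzyloxymethyl)-2-(4-benzyloxy-3-methoxyphenyl)-7-methoxy-2,3-dihydrobenzofuran-5-carboxylate
Conditions: NaH, BnBr, Bu4NI (cat.), THF/DMF, 0 °C to rt
Reagents that add atoms: benzyl bromide BrCc1ccccc1
Why: Williamson benzylation of the only free hydroxyl gives an ether that tolerates hydride, bromination and amide bases and leaves in the final hydrogenolysis.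

Step 10
Reactants: 15 methyl (2S,3R)-3-(benzyloxymethyl)-2-(4-benzyloxy-3-methoxyphenyl)-7-methoxy-2,3-dihydrobenzofuran-5-carboxylate
Product: 16 [(2S,3R)-3-(benzyloxymethyl)-2-(4-benzyloxy-3-methoxyphenyl)-7-methoxy-2,3-dihydrobenzofuran-5-yl]methanol
Conditions: iBu2AlH, CH2Cl2, −78 to 0 °C; aq. KNaC4H4O6 work-up
Reagents that add atoms: none
Why: Hydride reduction of the aryl ester by iBu2AlH to the benzylic alcohol, all ethers being inert.

Step 11
Reactants: 16 [(2S,3R)-3-(benzyloxymethyl)-2-(4-benzyloxy-3-methoxyphenyl)-7-methoxy-2,3-dihydrobenzofuran-5-yl]methanol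
Product: 17 (2S,3R)-3-(benzyloxymethyl)-2-(4-benzyloxy-3-methoxyphenyl)-5-(bromomethyl)-7-methoxy-2,3-dihydrobenzofuran
Conditions: CBr4, PPh3, CH2Cl2, 0 °C
Reagents that add atoms: carbon tetrabromide BrC(Br)(Br)Br
Why: Appel reaction, bromide displacing the alkoxyphosphonium group at the primary benzylic carbon under neutral conditions that do not ionise the dihydrobenzofuran.

Step 12
Reactants: 18 3-(4-hydroxy-3-methoxyphenyl)propanoic acid
Product: 20 3-[4-(tert-butyldimethylsilyloxy)-3-methoxyphenyl]propanoic acid, via bis-silyl derivative 19 (not isolated)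
Conditions: TBSCl, imidazole, DMF, rt; then AcOH, THF/H2O, rt
Reagents that add atoms: tert-butyldimethylsilyl chloride CC(C)(C)[Si](C)(C)Cl
Why: Silylation of both acidic OH groups followed by selective hydrolysis of the far more labile silyl ester leaves the aryl silyl ether, which tolerates the amide bases and hydrides used next.

Step 13
Reactants: 20 3-[4-(tert-butyldimethylsilyloxy)-3-methoxyphenyl]propanoic acid; 7 (S)-4-benzyloxazolidin-2-one
Product: 22 (4S)-4-benzyl-3-{3-[4-(tert-butyldimethylsilyloxy)-3-methoxyphenyl]propanoyl}oxazolidin-2-one, via mixed pivalic anhydride 21 (not isolated)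
Conditions: PivCl, Et3N, THF, −20 °C; then 7, LiCl, −20 °C to rt
Reagents that add atoms: none
Why: N-acylation of the oxazolidinone by the mixed pivalic anhydride at its less hindered carbonyl, as in step 5.

Step 14
Reactants: 22 (4S)-4-benzyl-3-{3-[4-(tert-butyldimethylsilyloxy)-3-methoxyphenyl]propanoyl}oxazolidin-2-one
Product: 23 tert-butyl (3R)-4-[(4S)-4-benzyl-2-oxooxazolidin-3-yl]-3-[4-(tert-butyldimethylsilyloxy)-3-methoxybenzyl]-4-oxobutanoate
Conditions: NaN(SiMe3)2, THF, −78 °C; tert-butyl bromoacetate, −78 to −40 °C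
Reagents that add atoms: tert-butyl bromoacetate CC(C)(C)OC(=O)CBr
Why: Evans alkylation in which the chelated Z sodium enolate is alkylated on the face opposite the benzyl group of the (S)-auxiliary, setting the future lactone C4 with the R configuration.

Step 15
Reactants: 23 tert-butyl (3R)-4-[(4S)-4-benzyl-2-oxooxazolidin-3-yl]-3-[4-(tert-butyldimethylsilyloxy)-3-methoxybenzyl]-4-oxobutanoate
Product: 25 (4R)-4-[4-(tert-butyldimethylsilyloxy)-3-methoxybenzyl]oxolan-2-one, via hydroxy tert-butyl ester 24 (not isolated)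
Conditions: LiBH4, MeOH (1 equiv), THF, 0 °C; then CF3CO2H, CH2Cl2, 0 °C to rt
Reagents that add atoms: none
Why: LiBH4 reductively cleaves the imide faster than it attacks the tert-butyl ester, and CF3CO2H then removes the tert-butyl group as isobutene with spontaneous γ-lactonisation, the stereocentre being untouched.

Step 16
Reactants: 25 (4R)-4-[4-(tert-butyldimethylsilyloxy)-3-methoxybenzyl]oxolan-2-one; 17 dihydrobenzofuran benzylic bromide
Product: 26 (3R,4R)-3-{[(2S,3R)-3-(benzyloxymethyl)-2-(4-benzyloxy-3-methoxyphenyl)-7-methoxy-2,3-dihydrobenzofuran-5-yl]methyl}-4-[4-(tert-butyldimethylsilyloxy)-3-methoxybenzyl]oxolan-2-one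
Conditions: LiN(SiMe3)2, THF, −78 °C; then 17, −78 to −30 °C
Reagents that add atoms: none
Why: Lactone enolate alkylation (SN2 at the benzylic bromide) in which the electrophile enters anti to the C4 benzyl group, setting C3 as R and giving the 3,4-trans lactone.

Step 17
Reactants: 26 silyl-protected trans lactone; 27 (R)-4-benzyl-3-(chloroacetyl)oxazolidin-2-one
Product: 29 ring B aryloxyacetyl imide, via tetrabutylammonium phenolate 28 (not isolated)
Conditions: Bu4NF (1.05 equiv), THF, 0 °C; then 27, Bu4NI (cat.), 0 °C to rt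
Reagents that add atoms: none
Why: Fluoride cleaves only the aryl silyl ether and the naked tetrabutylammonium phenolate, too weakly basic to enolise the lactone, is O-alkylated in situ by the α-chloro imide (Williamson ether synthesis).

Step 18
Reactants: 29 ring B aryloxyacetyl imide; 10 4-(benzyloxy)-3-methoxybenzaldehyde
Product: 30 (2R,3S) syn aldol adduct
Conditions: Bu2BOTf, iPr2NEt, CH2Cl2, −78 to 0 °C; 10, −78 to 0 °C; then pH 7 buffer, MeOH, H2O2, 0 °C
Reagents that add atoms: none
Why: Evans syn aldol of the aryloxyacetyl imide, the Z boron enolate reacting through a Zimmerman–Traxler chair on the face opposite the benzyl group of the (R)-auxiliary, which fixes the ether-bearing carbon in its final configuration and the carbinol carbon as the epimer that step 19 inverts.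

Step 19
Reactants: 30 (2R,3S) syn aldol adduct
Product: 31 (2R,3R) 4-nitrobenzoate
Conditions: PPh3, DIAD, 4-nitrobenzoic acid, THF, 0 °C to rt
Reagents that add atoms: 4-nitrobenzoic acid OC(=O)c1ccc(cc1)[N+](=O)[O-]
Why: Mitsunobu reaction in which the benzylic hydroxyl is activated as an alkoxyphosphonium ion and displaced by 4-nitrobenzoate with SN2 inversion, turning the syn (threo) adduct into the anti (erythro) series.

Step 20
Reactants: 31 (2R,3R) 4-nitrobenzoate
Product: 33 tri-O-benzyl ether of the target, via nitrobenzoate alcohol 32 (not isolated)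
Conditions: NaBH4, THF/H2O (4:1), 0 °C; then K2CO3 (0.2 equiv), MeOH, 0 °C
Reagents that add atoms: none
Why: Borohydride cleavage of the N-acyloxazolidinone (hydride attacks the activated imide carbonyl far faster than the γ-lactone) gives the primary alcohol, and carbonate-catalysed transesterification with methanol then releases the benzylic alcohol, neither event touching a stereocentre.

Step 21
Reactants: 33 tri-O-benzyl ether of the target
Product: 34 CNP0265599.1 (target)
Conditions: H2 (1 atm), Pd/C, EtOAc/MeOH, rt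
Reagents that add atoms: none
Why: Heterogeneous hydrogenolysis should cleave the three O-benzyl groups faster than the cyclic benzylic ether of the dihydrobenzofuran or the benzylic alcohol, so stopping after three equivalents of hydrogen should give the target.

Compound list

1 | methyl vanillate (methyl 4-hydroxy-3-methoxybenzoate) | COC(=O)c1ccc(O)c(OC)c1 | starting material
2 | methyl 4-(allyloxy)-3-methoxybenzoate | COC(=O)c1ccc(OCC=C)c(OC)c1 | intermediate
3 | methyl 3-allyl-4-hydroxy-5-methoxybenzoate | COC(=O)c1cc(CC=C)c(O)c(OC)c1 | intermediate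
4 | methyl 3-allyl-5-methoxy-4-(methoxymethoxy)benzoate | COC(=O)c1cc(CC=C)c(OCOC)c(OC)c1 | intermediate
5 | methyl 3-methoxy-4-(methoxymethoxy)-5-(2-oxoethyl)benzoate | COC(=O)c1cc(CC=O)c(OCOC)c(OC)c1 | intermediate (not isolated)
6 | 2-[3-methoxy-5-(methoxycarbonyl)-2-(methoxymethoxy)phenyl]acetic acid | COC(=O)c1cc(CC(O)=O)c(OCOC)c(OC)c1 | intermediate
7 | (S)-4-benzyloxazolidin-2-one | O=C1N[C@@H](Cc2ccccc2)CO1 | starting material
8 | mixed anhydride of 6 with pivalic acid | COC(=O)c1cc(CC(=O)OC(=O)C(C)(C)C)c(OCOC)c(OC)c1 | intermediate (not isolated)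
9 | methyl 3-{2-[(4S)-4-benzyl-2-oxooxazolidin-3-yl]-2-oxoethyl}-5-methoxy-4-(methoxymethoxy)benzoate | COC(=O)c1cc(CC(=O)N2[C@@H](Cc3ccccc3)COC2=O)c(OCOC)c(OC)c1 | intermediate
10 | 4-(benzyloxy)-3-methoxybenzaldehyde | COc1cc(C=O)ccc1OCc1ccccc1 | starting material
11 | methyl 3-{(2S,3S)-1-[(4S)-4-benzyl-2-oxooxazolidin-3-yl]-3-(4-benzyloxy-3-methoxyphenyl)-3-hydroxy-1-oxopropan-2-yl}-5-methoxy-4-(methoxymethoxy)benzoate | O=C1OC[C@H](Cc2ccccc2)N1C(=O)[C@@H](c1cc(C(=O)OC)cc(OC)c1OCOC)[C@H](O)c1ccc(OCc2ccccc2)c(OC)c1 | intermediate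
12 | methyl 3-[(1S,2R)-1-(4-benzyloxy-3-methoxyphenyl)-1,3-dihydroxypropan-2-yl]-5-methoxy-4-(methoxymethoxy)benzoate | OC[C@@H](c1cc(C(=O)OC)cc(OC)c1OCOC)[C@H](O)c1ccc(OCc2ccccc2)c(OC)c1 | intermediate
13 | methyl 3-[(1S,2R)-1-(4-benzyloxy-3-methoxyphenyl)-1,3-dihydroxypropan-2-yl]-4-hydroxy-5-methoxybenzoate | OC[C@@H](c1cc(C(=O)OC)cc(OC)c1O)[C@H](O)c1ccc(OCc2ccccc2)c(OC)c1 | intermediate (not isolated)
14 | methyl (2S,3R)-2-(4-benzyloxy-3-methoxyphenyl)-3-(hydroxymethyl)-7-methoxy-2,3-dihydrobenzofuran-5-carboxylate | COC(=O)c1cc(OC)c2c(c1)[C@H](CO)[C@@H](c1ccc(OCc3ccccc3)c(OC)c1)O2 | intermediate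
15 | methyl (2S,3R)-3-(benzyloxymethyl)-2-(4-benzyloxy-3-methoxyphenyl)-7-methoxy-2,3-dihydrobenzofuran-5-carboxylate | COC(=O)c1cc(OC)c2c(c1)[C@H](COCc1ccccc1)[C@@H](c1ccc(OCc3ccccc3)c(OC)c1)O2 | intermediate
16 | [(2S,3R)-3-(benzyloxymethyl)-2-(4-benzyloxy-3-methoxyphenyl)-7-methoxy-2,3-dihydrobenzofuran-5-yl]methanol | OCc1cc(OC)c2c(c1)[C@H](COCc1ccccc1)[C@@H](c1ccc(OCc3ccccc3)c(OC)c1)O2 | intermediate
17 | (2S,3R)-3-(benzyloxymethyl)-2-(4-benzyloxy-3-methoxyphenyl)-5-(bromomethyl)-7-methoxy-2,3-dihydrobenzofuran | BrCc1cc(OC)c2c(c1)[C@H](COCc1ccccc1)[C@@H](c1ccc(OCc3ccccc3)c(OC)c1)O2 | intermediate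
18 | 3-(4-hydroxy-3-methoxyphenyl)propanoic acid | COc1cc(CCC(O)=O)ccc1O | starting material
19 | tert-butyldimethylsilyl 3-[4-(tert-butyldimethylsilyloxy)-3-methoxyphenyl]propanoate | COc1cc(CCC(=O)O[Si](C)(C)C(C)(C)C)ccc1O[Si](C)(C)C(C)(C)C | intermediate (not isolated)
20 | 3-[4-(tert-butyldimethylsilyloxy)-3-methoxyphenyl]propanoic acid | COc1cc(CCC(O)=O)ccc1O[Si](C)(C)C(C)(C)C | intermediate
21 | mixed anhydride of 20 with pivalic acid | COc1cc(CCC(=O)OC(=O)C(C)(C)C)ccc1O[Si](C)(C)C(C)(C)C | intermediate (not isolated)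
22 | (4S)-4-benzyl-3-{3-[4-(tert-butyldimethylsilyloxy)-3-methoxyphenyl]propanoyl}oxazolidin-2-one | COc1cc(CCC(=O)N2[C@@H](Cc3ccccc3)COC2=O)ccc1O[Si](C)(C)C(C)(C)C | intermediate
23 | tert-butyl (3R)-4-[(4S)-4-benzyl-2-oxooxazolidin-3-yl]-3-[4-(tert-butyldimethylsilyloxy)-3-methoxybenzyl]-4-oxobutanoate | O=C1OC[C@H](Cc2ccccc2)N1C(=O)[C@H](Cc1ccc(O[Si](C)(C)C(C)(C)C)c(OC)c1)CC(=O)OC(C)(C)C | intermediate
24 | tert-butyl (3R)-3-(hydroxymethyl)-4-[4-(tert-butyldimethylsilyloxy)-3-methoxyphenyl]butanoate | OC[C@H](Cc1ccc(O[Si](C)(C)C(C)(C)C)c(OC)c1)CC(=O)OC(C)(C)C | intermediate (not isolated)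
25 | (4R)-4-[4-(tert-butyldimethylsilyloxy)-3-methoxybenzyl]oxolan-2-one | COc1cc(C[C@H]2COC(=O)C2)ccc1O[Si](C)(C)C(C)(C)C | intermediate
26 | (3R,4R)-3-{[(2S,3R)-3-(benzyloxymethyl)-2-(4-benzyloxy-3-methoxyphenyl)-7-methoxy-2,3-dihydrobenzofuran-5-yl]methyl}-4-[4-(tert-butyldimethylsilyloxy)-3-methoxybenzyl]oxolan-2-one | CC(C)(C)[Si](C)(C)Oc1ccc(C[C@H]2COC(=O)[C@@H]2Cc2cc(OC)c3c(c2)[C@H](COCc2ccccc2)[C@@H](c2ccc(OCc4ccccc4)c(OC)c2)O3)cc1OC | intermediate
27 | (R)-4-benzyl-3-(chloroacetyl)oxazolidin-2-one | O=C1OC[C@@H](Cc2ccccc2)N1C(=O)CCl | starting material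
28 | tetrabutylammonium phenolate of ring B (26 with the silyl group replaced by the ion pair) | CCCC[N+](CCCC)(CCCC)CCCC.[O-]c1ccc(C[C@H]2COC(=O)[C@@H]2Cc2cc(OC)c3c(c2)[C@H](COCc2ccccc2)[C@@H](c2ccc(OCc4ccccc4)c(OC)c2)O3)cc1OC | intermediate (not isolated)
29 | (3R,4R)-4-(4-{2-[(4R)-4-benzyl-2-oxooxazolidin-3-yl]-2-oxoethoxy}-3-methoxybenzyl)-3-{[(2S,3R)-3-(benzyloxymethyl)-2-(4-benzyloxy-3-methoxyphenyl)-7-methoxy-2,3-dihydrobenzofuran-5-yl]methyl}oxolan-2-one | O=C1OC[C@@H](Cc2ccccc2)N1C(=O)COc1ccc(C[C@H]2COC(=O)[C@@H]2Cc2cc(OC)c3c(c2)[C@H](COCc2ccccc2)[C@@H](c2ccc(OCc4ccccc4)c(OC)c2)O3)cc1OC | intermediate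
30 | syn aldol adduct: 29 in which the OCH2 carbon carries the CH(OH)(4-benzyloxy-3-methoxyphenyl) group, (2R,3S) in the propanoyl chain | COc1cc([C@H](O)[C@H](C(=O)N2[C@H](Cc3ccccc3)COC2=O)Oc2ccc(C[C@H]3COC(=O)[C@@H]3Cc3cc(OC)c4c(c3)[C@H](COCc3ccccc3)[C@@H](c3ccc(OCc5ccccc5)c(OC)c3)O4)cc2OC)ccc1OCc1ccccc1 | intermediate
31 | 4-nitrobenzoate of the C3 epimer of 30, (2R,3R) in the propanoyl chain | COc1cc([C@@H](OC(=O)c2ccc(cc2)[N+](=O)[O-])[C@H](C(=O)N2[C@H](Cc3ccccc3)COC2=O)Oc2ccc(C[C@H]3COC(=O)[C@@H]3Cc3cc(OC)c4c(c3)[C@H](COCc3ccccc3)[C@@H](c3ccc(OCc5ccccc5)c(OC)c3)O4)cc2OC)ccc1OCc1ccccc1 | intermediate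
32 | (3R,4R)-4-[4-({(1R,2S)-1-(4-benzyloxy-3-methoxyphenyl)-3-hydroxy-1-(4-nitrobenzoyloxy)propan-2-yl}oxy)-3-methoxybenzyl]-3-{[(2S,3R)-3-(benzyloxymethyl)-2-(4-benzyloxy-3-methoxyphenyl)-7-methoxy-2,3-dihydrobenzofuran-5-yl]methyl}oxolan-2-one | COc1cc([C@@H](OC(=O)c2ccc(cc2)[N+](=O)[O-])[C@H](CO)Oc2ccc(C[C@H]3COC(=O)[C@@H]3Cc3cc(OC)c4c(c3)[C@H](COCc3ccccc3)[C@@H](c3ccc(OCc5ccccc5)c(OC)c3)O4)cc2OC)ccc1OCc1ccccc1 | intermediate (not isolated)
33 | (3R,4R)-4-[4-({(1R,2S)-1-(4-benzyloxy-3-methoxyphenyl)-1,3-dihydroxypropan-2-yl}oxy)-3-methoxybenzyl]-3-{[(2S,3R)-3-(benzyloxymethyl)-2-(4-benzyloxy-3-methoxyphenyl)-7-methoxy-2,3-dihydrobenzofuran-5-yl]methyl}oxolan-2-one | COc1cc([C@@H](O)[C@H](CO)Oc2ccc(C[C@H]3COC(=O)[C@@H]3Cc3cc(OC)c4c(c3)[C@H](COCc3ccccc3)[C@@H](c3ccc(OCc5ccccc5)c(OC)c3)O4)cc2OC)ccc1OCc1ccccc1 | intermediate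
34 | CNP0265599.1: (3R,4R)-4-[4-({(1R,2S)-1,3-dihydroxy-1-(4-hydroxy-3-methoxyphenyl)propan-2-yl}oxy)-3-methoxybenzyl]-3-{[(2S,3R)-2-(4-hydroxy-3-methoxyphenyl)-3-(hydroxymethyl)-7-methoxy-2,3-dihydrobenzofuran-5-yl]methyl}oxolan-2-one | COc1cc([C@@H](O)[C@H](CO)Oc2ccc(C[C@H]3COC(=O)[C@@H]3Cc3cc(OC)c4c(c3)[C@H](CO)[C@@H](c3ccc(O)c(OC)c3)O4)cc2OC)ccc1O | target

Total step count: 21. Longest linear sequence: 17 steps (steps 1–11 and 16–21, from methyl vanillate); the lactone branch (steps 12–15) has 4 steps.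

Steps most likely to fail

1. Step 19 (Mitsunobu inversion). The alkoxyphosphonium ion sits on an electron-rich benzylic carbon next to an acidic α-hydrogen, so elimination to the α-aryloxy cinnamoyl imide or partial ionisation with loss of stereochemical fidelity may compete with clean SN2 displacement. Fallback by oxidation and chelation-controlled reduction: setting out from 30, NaBH4 in THF/H2O removes the auxiliary to give the threo diol F1; TBSCl and imidazole silylate the primary hydroxyl to give the silyl ether F2; Dess–Martin periodinane (NaHCO3, CH2Cl2) oxidises the benzylic alcohol to the α-aryloxy ketone F3; Zn(BH4)2 in Et2O at −78 °C delivers hydride through the chelate between the carbonyl and the aryloxy oxygen to give the erythro alcohol F4; Bu4NF removes the silyl group and the route is rejoined at 33.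

2. Step 8 (key ring closure). Capture of the benzylic cation by methanol or loss of the C3 proton to a stilbene may outrun attack by the ester-deactivated phenol, and the trans preference may be incomplete. Fallback by generating the same cation through hydride abstraction from a deoxy precursor: setting out from 6, DCC/DMAP acylation of (R)-4-benzyloxazolidin-2-one gives the antipodal imide F5 (the chelated alkylation enolate reacts on the face opposite to that of the boron aldol, hence the other auxiliary); Evans alkylation with NaN(SiMe3)2 and 4-(benzyloxy)-3-methoxybenzyl bromide gives the 2,3-diarylpropanoyl imide F6; NaBH4 in THF/H2O gives the primary alcohol F7; HCl in MeOH removes the MOM group to give the phenol F8; DDQ in CH2Cl2 then abstracts hydride from the benzylic CH2 of ring C and the phenol closes the same O1–C2 bond trans to the C3 substituent, rejoining the route at 14.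

3. Step 20 (auxiliary removal beside the lactone). Borohydride may begin to reduce the γ-lactone before the imide is consumed, and the basic methanolysis may open the lactone or let the acyl group migrate. Fallback by hydrolysis and chemoselective borane reduction: setting out from 31, LiOH/H2O2 in THF/H2O at 0 °C cleaves auxiliary and nitrobenzoate and, after acidification (which recloses the lactone), gives the hydroxy acid F9; BH3·SMe2 in THF at 0 °C reduces the free carboxylic acid in preference to the lactone and the route is rejoined at 33.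

Further compounds

F1 | step 19 | threo diol, (1S,2S) epimer of 33 at the benzylic carbinol | COc1cc([C@H](O)[C@H](CO)Oc2ccc(C[C@H]3COC(=O)[C@@H]3Cc3cc(OC)c4c(c3)[C@H](COCc3ccccc3)[C@@H](c3ccc(OCc5ccccc5)c(OC)c3)O4)cc2OC)ccc1OCc1ccccc1
F2 | step 19 | primary tert-butyldimethylsilyl ether of F1 | COc1cc([C@H](O)[C@H](CO[Si](C)(C)C(C)(C)C)Oc2ccc(C[C@H]3COC(=O)[C@@H]3Cc3cc(OC)c4c(c3)[C@H](COCc3ccccc3)[C@@H](c3ccc(OCc5ccccc5)c(OC)c3)O4)cc2OC)ccc1OCc1ccccc1
F3 | step 19 | (2S)-α-aryloxy ketone obtained from F2 by oxidation of the benzylic alcohol | COc1cc(C(=O)[C@H](CO[Si](C)(C)C(C)(C)C)Oc2ccc(C[C@H]3COC(=O)[C@@H]3Cc3cc(OC)c4c(c3)[C@H](COCc3ccccc3)[C@@H](c3ccc(OCc5ccccc5)c(OC)c3)O4)cc2OC)ccc1OCc1ccccc1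
F4 | step 19 | primary tert-butyldimethylsilyl ether of 33, (1R,2S) | COc1cc([C@@H](O)[C@H](CO[Si](C)(C)C(C)(C)C)Oc2ccc(C[C@H]3COC(=O)[C@@H]3Cc3cc(OC)c4c(c3)[C@H](COCc3ccccc3)[C@@H](c3ccc(OCc5ccccc5)c(OC)c3)O4)cc2OC)ccc1OCc1ccccc1
F5 | step 8 | methyl 3-{2-[(4R)-4-benzyl-2-oxooxazolidin-3-yl]-2-oxoethyl}-5-methoxy-4-(methoxymethoxy)benzoate | COC(=O)c1cc(CC(=O)N2[C@H](Cc3ccccc3)COC2=O)c(OCOC)c(OC)c1
F6 | step 8 | methyl 3-{(2R)-1-[(4R)-4-benzyl-2-oxooxazolidin-3-yl]-3-(4-benzyloxy-3-methoxyphenyl)-1-oxopropan-2-yl}-5-methoxy-4-(methoxymethoxy)benzoate | O=C1OC[C@@H](Cc2ccccc2)N1C(=O)[C@@H](c1cc(C(=O)OC)cc(OC)c1OCOC)Cc1ccc(OCc2ccccc2)c(OC)c1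
F7 | step 8 | methyl 3-[(2R)-1-(4-benzyloxy-3-methoxyphenyl)-3-hydroxypropan-2-yl]-5-methoxy-4-(methoxymethoxy)benzoate | OC[C@@H](c1cc(C(=O)OC)cc(OC)c1OCOC)Cc1ccc(OCc2ccccc2)c(OC)c1
F8 | step 8 | methyl 3-[(2R)-1-(4-benzyloxy-3-methoxyphenyl)-3-hydroxypropan-2-yl]-4-hydroxy-5-methoxybenzoate | OC[C@@H](c1cc(C(=O)OC)cc(OC)c1O)Cc1ccc(OCc2ccccc2)c(OC)c1
F9 | step 20 | (2R,3R)-3-(4-benzyloxy-3-methoxyphenyl)-3-hydroxy-2-(ring B aryloxy)propanoic acid corresponding to 33 with CO2H in place of CH2OH | COc1cc([C@@H](O)[C@H](C(O)=O)Oc2ccc(C[C@H]3COC(=O)[C@@H]3Cc3cc(OC)c4c(c3)[C@H](COCc3ccccc3)[C@@H](c3ccc(OCc5ccccc5)c(OC)c3)O4)cc2OC)ccc1OCc1ccccc1
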